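**Strategy**

Everything rests on closing the pyran ring at C3=C4 by enantioselective ring-closing metathesis of an achiral triene: an ortho-vinyl aryl ether of 3-methylpenta-1,4-dien-3-ol. The step exploits a hidden symmetry at C2 of the pyran ring, whose ring neighbour C3 and first side-chain carbon both map onto vinyl groups, making C2 a prochiral divinyl carbinol carbon. A chiral molybdenum alkylidene picks one vinyl group, so one operation closes the ring, forms C3=C4 and sets the quaternary C2 stereocentre. The spare vinyl group then receives the side chain by hydroboration and B-alkyl Suzuki coupling with a cyclogeranyl-derived vinyl iodide (CBS reduction, Claisen chirality transfer). Bromine masks the C6 hydroxyl.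

Key step: step 4

Target as planned: (S)-2-methyl-2-{(E)-4-methyl-6-[(S)-2,6,6-trimethylcyclohex-2-en-1-yl]hex-3-en-1-yl}-2H-chromen-6-ol (both stereocentres S, side-chain alkene E).

Assumption: 2,4,4-trimethylcyclohex-2-en-1-one and both antipodes of the molybdenum biphenolate catalyst are taken as catalogue items. Remark: 2H-chromenes can lose configuration at C2 by reversible electrocyclic ring opening, so all operations from step 4 on are run in the dark and below 40 °C.

**Route**

Step 1
Reactants: 1 ethyl acetate
Product: 3 3-methylpenta-1,4-dien-3-ol, via but-3-en-2-one 2 (not isolated)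
Conditions: CH2=CHMgBr (2.2 equiv), THF, 0 °C to rt; aq NH4Cl
Reagents that add atoms: vinylmagnesium bromide, C=C[Mg]Br
Why: double Grignard addition to an ester, in which the ketone formed first is more electrophilic than the ester, should give the symmetric tertiary carbinol without any stereocentre.

Step 2
Reactants: 3 3-methylpenta-1,4-dien-3-ol; 4 5-bromo-2-fluorobenzaldehyde
Product: 6 5-bromo-2-[(3-methylpenta-1,4-dien-3-yl)oxy]benzaldehyde, via potassium alkoxide 5 (not isolated)
Conditions: KHMDS (1.05 equiv), THF, 0 °C; then 4, 0 °C to rt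
Reagents that add atoms: none
Why: nucleophilic aromatic substitution (addition–elimination) of fluoride, activated by the ortho formyl group and inductively by the para bromine, should attach the tertiary alkoxide to the ring, a bond that SN2 chemistry at the tertiary carbon cannot make.

Step 3
Reactants: 6 5-bromo-2-[(3-methylpenta-1,4-dien-3-yl)oxy]benzaldehyde
Product: 7 4-bromo-2-ethenyl-1-[(3-methylpenta-1,4-dien-3-yl)oxy]benzene
Conditions: Ph3PCH3Br, KOtBu, THF, 0 °C to rt
Reagents that add atoms: methyltriphenylphosphonium bromide, C[P+](c1ccccc1)(c1ccccc1)c1ccccc1.[Br-]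
Why: Wittig methylenation of an aryl aldehyde with a non-stabilised ylide is mild and non-acidic, so the tertiary bis-allylic aryl ether should survive.

Step 4
Reactants: 7 4-bromo-2-ethenyl-1-[(3-methylpenta-1,4-dien-3-yl)oxy]benzene
Product: 8 (S)-6-bromo-2-ethenyl-2-methyl-2H-chromene
Conditions: Mo(N-2,6-iPr2C6H3)(CHCMe2Ph)(3,3'-tBu2-5,5',6,6'-Me4-biphenyl-2,2'-diolate), single enantiomer, 5 mol%, C6H6, 22 °C, N2, dark
Reagents that add atoms: none
Why: The alkylidene should exchange onto the unhindered styrene terminus, and the resulting molybdenum benzylidene then undergoes [2+2] cycloaddition and cycloreversion with one of the two enantiotopic vinyl groups, releasing ethene and forming C3=C4. The closest known reaction type is enantioselective desymmetrising ring-closing metathesis of prochiral trienes to cyclic tertiary ethers with chiral molybdenum diolate alkylidenes, combined with ring-closing metathesis of styrenyl ethers to 2H-chromenes. One ring is closed, the six-membered pyran ring O1–C2–C3=C4–C4a–C8a, by olefin metathesis between the styrenyl CH (C4) and a vinyl CH (C3). The only new stereocentre, C2, is controlled by the chiral diolate, which decides which vinyl group enters the metallacyclobutane; the sense of induction cannot be predicted with confidence, so the diolate antipode that gives the S product is fixed in the first run by correlation at the end of the route. The step needs only group selectivity between two identical vinyl groups, because the substrate carries no other alkene and the spare vinyl group of the product sits on a quaternary carbon and should be slow to react further. Loss of ethene drives the closure.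

Step 5
Reactants: 9 2,4,4-trimethylcyclohex-2-en-1-one
Product: 10 (R)-2,4,4-trimethylcyclohex-2-en-1-ol
Conditions: (S)-Me-CBS (10 mol%), BH3·SMe2 (0.6 equiv), THF, −20 °C
Reagents that add atoms: none
Why: in the Corey–Bakshi–Shibata reduction the 2-methylalkenyl arm acts as the large group, so the (S)-oxazaborolidine is expected to give the (R)-allylic alcohol (the antipodal catalyst is used if the first run shows the opposite sense).

Step 6
Reactants: 10 (R)-2,4,4-trimethylcyclohex-2-en-1-ol
Product: 12 ethyl (S)-2-(2,6,6-trimethylcyclohex-2-en-1-yl)acetate, via ketene acetal 11 (not isolated)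
Conditions: MeC(OEt)3 (5 equiv), EtCO2H (5 mol%), 140 °C, EtOH distilled off
Reagents that add atoms: triethyl orthoacetate, CCOC(C)(OCC)OCC
Why: the Johnson–Claisen rearrangement is suprafacial, so the C–O bond of the (R)-alcohol is exchanged for a C–C bond on the same ring face at the carbon next to the gem-dimethyl group, which sets the (S)-centre by 1,3-chirality transfer and moves the double bond to the methyl-bearing position.

Step 7
Reactants: 12 ethyl (S)-2-(2,6,6-trimethylcyclohex-2-en-1-yl)acetate
Product: 13 (S)-2-(2,6,6-trimethylcyclohex-2-en-1-yl)ethan-1-ol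
Conditions: LiAlH4, Et2O, 0 °C
Reagents that add atoms: none
Why: hydride reduction of the ester to the primary alcohol leaves the ring alkene and the non-enolisable ring stereocentre untouched.

Step 8
Reactants: 13 (S)-2-(2,6,6-trimethylcyclohex-2-en-1-yl)ethan-1-ol
Product: 14 (S)-6-(2-iodoethyl)-1,5,5-trimethylcyclohex-1-ene
Conditions: I2, PPh3, imidazole, CH2Cl2, 0 °C to rt
Reagents that add atoms: iodine, II
Why: Appel iodination of an unhindered primary alcohol runs under buffered conditions that should spare the trisubstituted ring alkene.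

Step 9
Reactants: 14 (S)-6-(2-iodoethyl)-1,5,5-trimethylcyclohex-1-ene
Product: 15 (S)-6-(but-3-yn-1-yl)-1,5,5-trimethylcyclohex-1-ene
Conditions: LiC≡CH·H2NCH2CH2NH2 (2 equiv), DMSO, rt
Reagents that add atoms: lithium acetylide ethylenediamine complex, [Li+].[C-]#C.NCCN
Why: SN2 alkylation of acetylide by a primary iodide in a dipolar aprotic solvent should give the terminal alkyne.

Step 10
Reactants: 15 (S)-6-(but-3-yn-1-yl)-1,5,5-trimethylcyclohex-1-ene
Product: 17 (S)-6-[(E)-4-iodo-3-methylbut-3-en-1-yl]-1,5,5-trimethylcyclohex-1-ene, via alkenyldimethylalane 16 (not isolated)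
Conditions: AlMe3 (2 equiv), ZrCp2Cl2 (0.25 equiv), CH2Cl2, 0 °C to rt; then I2, THF, −30 °C
Reagents that add atoms: trimethylaluminium, C[Al](C)C; iodine, II
Why: Negishi zirconium-catalysed carboalumination adds methyl and aluminium syn across the terminal alkyne with methyl on the internal carbon, and iodinolysis with retention fixes the E trisubstituted alkene while the trisubstituted ring alkene stays inert.

Step 11
Reactants: 8 (S)-6-bromo-2-ethenyl-2-methyl-2H-chromene; 17 (S)-6-[(E)-4-iodo-3-methylbut-3-en-1-yl]-1,5,5-trimethylcyclohex-1-ene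
Product: 19 (S)-6-bromo-2-methyl-2-{(E)-4-methyl-6-[(S)-2,6,6-trimethylcyclohex-2-en-1-yl]hex-3-en-1-yl}-2H-chromene, via B-alkyl-9-BBN 18 (not isolated)
Conditions: 9-BBN dimer (0.55 equiv), THF, 0 °C to rt; then 17, PdCl2(dppf) (5 mol%), AsPh3, aq Cs2CO3, DMF, rt, dark
Reagents that add atoms: none
Why: 9-BBN should hydroborate only the monosubstituted vinyl group in the anti-Markovnikov sense and not the cis-disubstituted C3=C4 bond, and the B-alkyl Suzuki–Miyaura coupling proceeds with retention of alkene geometry at room temperature, where oxidative addition to the vinyl iodide is much faster than to the electron-rich aryl bromide.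

Step 12
Reactants: 19 (S)-6-bromo-2-methyl-2-{(E)-4-methyl-6-[(S)-2,6,6-trimethylcyclohex-2-en-1-yl]hex-3-en-1-yl}-2H-chromene
Product: 22 (S)-2-methyl-2-{(E)-4-methyl-6-[(S)-2,6,6-trimethylcyclohex-2-en-1-yl]hex-3-en-1-yl}-2H-chromen-6-ol, via aryllithium 20 (not isolated), via dimethyl arylboronate 21 (not isolated)
Conditions: n-BuLi (1.1 equiv), THF, −78 °C; B(OMe)3, −78 to 0 °C; then 30% H2O2, aq NaOH, 0 °C, dark
Reagents that add atoms: hydrogen peroxide, OO
Why: bromine–lithium exchange, borylation and oxidative aryl migration from boron to oxygen should turn the aryl bromide into the phenol in one pot, since the alkenes do not react with basic hydrogen peroxide and neither stereocentre is involved.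

**Compound list**

1 | ethyl acetate | CCOC(C)=O | starting material
2 | but-3-en-2-one | CC(=O)C=C | intermediate
3 | 3-methylpenta-1,4-dien-3-ol | C=CC(C)(O)C=C | intermediate
4 | 5-bromo-2-fluorobenzaldehyde | O=Cc1cc(Br)ccc1F | starting material
5 | potassium 3-methylpenta-1,4-dien-3-olate | C=CC(C)([O-])C=C.[K+] | intermediate
6 | 5-bromo-2-[(3-methylpenta-1,4-dien-3-yl)oxy]benzaldehyde | C=CC(C)(C=C)Oc1ccc(Br)cc1C=O | intermediate
7 | 4-bromo-2-ethenyl-1-[(3-methylpenta-1,4-dien-3-yl)oxy]benzene | C=CC(C)(C=C)Oc1ccc(Br)cc1C=C | intermediate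
8 | (S)-6-bromo-2-ethenyl-2-methyl-2H-chromene | C=C[C@@]1(C)C=Cc2cc(Br)ccc2O1 | intermediate
9 | 2,4,4-trimethylcyclohex-2-en-1-one | CC1=CC(C)(C)CCC1=O | starting material
10 | (R)-2,4,4-trimethylcyclohex-2-en-1-ol | O[C@@H]1CCC(C)(C)C=C1C | intermediate
11 | 1-ethoxy-1-{[(R)-2,4,4-trimethylcyclohex-2-en-1-yl]oxy}ethene (ketene acetal) | C=C(OCC)O[C@@H]1CCC(C)(C)C=C1C | intermediate
12 | ethyl (S)-2-(2,6,6-trimethylcyclohex-2-en-1-yl)acetate | CC1=CCCC(C)(C)[C@@H]1CC(=O)OCC | intermediate
13 | (S)-2-(2,6,6-trimethylcyclohex-2-en-1-yl)ethan-1-ol | CC1=CCCC(C)(C)[C@@H]1CCO | intermediate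
14 | (S)-6-(2-iodoethyl)-1,5,5-trimethylcyclohex-1-ene | CC1=CCCC(C)(C)[C@@H]1CCI | intermediate
15 | (S)-6-(but-3-yn-1-yl)-1,5,5-trimethylcyclohex-1-ene | CC1=CCCC(C)(C)[C@@H]1CCC#C | intermediate
16 | dimethyl{(E)-2-methyl-4-[(S)-2,6,6-trimethylcyclohex-2-en-1-yl]but-1-en-1-yl}alane | CC1=CCCC(C)(C)[C@@H]1CC/C(C)=C/[Al](C)C | intermediate
17 | (S)-6-[(E)-4-iodo-3-methylbut-3-en-1-yl]-1,5,5-trimethylcyclohex-1-ene | CC1=CCCC(C)(C)[C@@H]1CC/C(C)=C/I | intermediate
18 | 9-{2-[(S)-6-bromo-2-methyl-2H-chromen-2-yl]ethyl}-9-borabicyclo[3.3.1]nonane | B1(C2CCCC1CCC2)CC[C@@]3(C)C=Cc4cc(Br)ccc4O3 | intermediate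
19 | (S)-6-bromo-2-methyl-2-{(E)-4-methyl-6-[(S)-2,6,6-trimethylcyclohex-2-en-1-yl]hex-3-en-1-yl}-2H-chromene | CC1=CCCC(C)(C)[C@@H]1CC/C(C)=C/CC[C@@]1(C)C=Cc2cc(Br)ccc2O1 | intermediate
20 | 6-lithio analogue of 19 (aryllithium) | CC1=CCCC(C)(C)[C@@H]1CC/C(C)=C/CC[C@@]1(C)C=Cc2cc([Li])ccc2O1 | intermediate
21 | dimethyl arylboronate (6-B(OMe)2 analogue of 19) | CC1=CCCC(C)(C)[C@@H]1CC/C(C)=C/CC[C@@]1(C)C=Cc2cc(B(OC)OC)ccc2O1 | intermediate
22 | (S)-2-methyl-2-{(E)-4-methyl-6-[(S)-2,6,6-trimethylcyclohex-2-en-1-yl]hex-3-en-1-yl}-2H-chromen-6-ol | CC1=CCCC(C)(C)[C@@H]1CC/C(C)=C/CC[C@@]1(C)C=Cc2cc(O)ccc2O1 | target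

**Step count and risks**

Total step count: 12. Longest linear sequence: 8 (steps 5 to 12); steps 1 to 4 form the convergent branch.

Steps most likely to fail:

1. Step 4. The catalyst may discriminate poorly between the two enantiotopic vinyl groups or favour the unwanted one, and traces of protic impurities may destroy the alkylidene before conversion is complete. The fallback sets out from 7 and comes back at 8. Ring closure with the achiral second-generation Grubbs catalyst RuCl2(H2IMes)(PCy3)(=CHPh) in CH2Cl2 at 40 °C should give racemic 6-bromo-2-ethenyl-2-methyl-2H-chromene F1. Its enantiomers are then separated by preparative supercritical-fluid chromatography on a polysaccharide chiral stationary phase, and the S enantiomer is 8. This replaces asymmetric catalysis by resolution at the cost of half the material.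

2. Step 2. Reversible addition of the hindered alkoxide to the formyl group and base-induced hydride transfer between aldehyde molecules may outrun substitution at a ring that bromine activates only weakly. The fallback sets out from 3 (as its salt 5) and comes back at 6. The alkoxide 5 is combined with 5-bromo-2-fluorobenzonitrile (THF, 0 °C to rt), whose cyano group activates more strongly and offers no competing carbonyl, to give 5-bromo-2-[(3-methylpenta-1,4-dien-3-yl)oxy]benzonitrile F2. Diisobutylaluminium hydride in toluene at −78 °C should reduce the nitrile to the N-(diisobutylalumanyl) aldimine F3, which is not isolated and is hydrolysed on buffered aqueous work-up to 6.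

3. Step 11. Insertion of zerovalent palladium into the aryl C–Br bond may compete with insertion into the vinyl C–I bond, so that the alkylborane couples with the aryl bromide of a second molecule and oligomers form. The fallback sets out from 8 and comes back at 22, with the bromine exchanged for a protected oxygen before the coupling.
   - Bromine–lithium exchange on 8 (n-BuLi, THF, −78 °C) gives the aryllithium F4, B(OMe)3 converts it into the dimethyl arylboronate F5, and H2O2/NaOH should oxidise this to (S)-2-ethenyl-2-methyl-2H-chromen-6-ol F6.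
   - TBSCl and imidazole in DMF give the tert-butyldimethylsilyl ether F7.
   - Hydroboration of F7 with 9-BBN gives the B-alkyl borane F8, which is coupled with 17 under the conditions of step 11, now without any competing aryl halide, to give the silyl ether of the target F9.
   - Bu4NF in THF at 0 °C releases 22.

**Further compounds**

F1 | step 4 | racemic 6-bromo-2-ethenyl-2-methyl-2H-chromene | C=CC1(C)C=Cc2cc(Br)ccc2O1
F2 | step 2 | 5-bromo-2-[(3-methylpenta-1,4-dien-3-yl)oxy]benzonitrile | C=CC(C)(C=C)Oc1ccc(Br)cc1C#N
F3 | step 2 | N-(diisobutylalumanyl) aldimine of 6 | C=CC(C)(C=C)Oc1ccc(Br)cc1C=N[Al](CC(C)C)CC(C)C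
F4 | step 11 | (S)-2-ethenyl-6-lithio-2-methyl-2H-chromene | C=C[C@@]1(C)C=Cc2cc([Li])ccc2O1
F5 | step 11 | dimethyl [(S)-2-ethenyl-2-methyl-2H-chromen-6-yl]boronate | C=C[C@@]1(C)C=Cc2cc(B(OC)OC)ccc2O1
F6 | step 11 | (S)-2-ethenyl-2-methyl-2H-chromen-6-ol | C=C[C@@]1(C)C=Cc2cc(O)ccc2O1
F7 | step 11 | tert-butyl{[(S)-2-ethenyl-2-methyl-2H-chromen-6-yl]oxy}dimethylsilane | C=C[C@@]1(C)C=Cc2cc(O[Si](C)(C)C(C)(C)C)ccc2O1
F8 | step 11 | 9-{2-[(S)-6-(tert-butyldimethylsilyloxy)-2-methyl-2H-chromen-2-yl]ethyl}-9-borabicyclo[3.3.1]nonane | B1(C2CCCC1CCC2)CC[C@@]3(C)C=Cc4cc(O[Si](C)(C)C(C)(C)C)ccc4O3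
F9 | step 11 | tert-butyldimethylsilyl ether of 22 | CC1=CCCC(C)(C)[C@@H]1CC/C(C)=C/CC[C@@]1(C)C=Cc2cc(O[Si](C)(C)C(C)(C)C)ccc2O1
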